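**Strategy.** Ring C is cut at O1–C8a and C4–C4a, so ring A enters as 3,5-dimethoxybenzyne and ring B as a racemic 3-hydroxy-2-arylpropanoate that already holds C2, C3 and C4. The key step exploits that ring A carries O1 (on C8a) and C4 (on C4a) on neighbouring carbons, flanked by the C5 oxygen: this oxygen polarises the C4a–C8a aryne, so the primary alkoxide adds at C8a and the C4a anion captures the ester. One operation thus closes ring C as an isoflavanone with the full ring A oxygenation. C3 and C4 are set together afterwards by dynamic kinetic transfer hydrogenation, and two allyl ethers are removed last.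

Key step: step 9

Remark: the target is read as the cis-(3R,4R)-isoflavan-4-ol; prenyl denotes 3-methylbut-2-en-1-yl and allyl denotes prop-2-en-1-yl.

**Ring A aryne precursor**

Step 1
Reactants: 1 3,5-dimethoxyphenol
Product: 2 3,5-dimethoxyphenyl N-isopropylcarbamate
Conditions: i-PrNCO, Et3N (cat.), CH2Cl2, rt
Reagents that add atoms: isopropyl isocyanate, CC(C)N=C=O
Why: Amine-catalysed addition of the phenol to the isocyanate (carbamoylation) installs a carbamate that directs ortho-metalation and can later be removed with mild base.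

Step 2
Reactants: 2 3,5-dimethoxyphenyl N-isopropylcarbamate
Product: 6 3,5-dimethoxy-2-(trimethylsilyl)phenyl N-isopropylcarbamate, via N-silyl carbamate 3 (not isolated), via ortho-lithiated N-silyl carbamate 4 (not isolated), via N-silyl C-silyl carbamate 5 (not isolated)
Conditions: TBSOTf, TMEDA, Et2O, 0 °C to rt; n-BuLi, TMEDA, −78 °C; TMSCl, −78 °C to rt; aq. NaHSO4
Reagents that add atoms: chlorotrimethylsilane, C[Si](C)(C)Cl; tert-butyldimethylsilyl trifluoromethanesulfonate, CC(C)(C)[Si](C)(C)OS(=O)(=O)C(F)(F)F (its silyl group stays only in 3, 4 and 5)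
Why: Directed ortho-metalation: the N-silylated carbamate and the flanking methoxy group together direct lithiation to C2, TMSCl traps the aryllithium, and the labile N–Si bond is hydrolysed on acidic work-up.

Step 3
Reactants: 6 3,5-dimethoxy-2-(trimethylsilyl)phenyl N-isopropylcarbamate
Product: 8 3,5-dimethoxy-2-(trimethylsilyl)phenyl trifluoromethanesulfonate, via free silylphenol 7 (not isolated)
Conditions: DBU, Et2NH, MeCN, 40 °C; then PhNTf2, rt
Reagents that add atoms: N-phenylbis(trifluoromethanesulfonimide), O=S(=O)(N(c1ccccc1)S(=O)(=O)C(F)(F)F)C(F)(F)F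
Why: E1cB cleavage of the N–H carbamate (the isocyanate is scavenged by Et2NH) frees the phenoxide, which is O-sulfonylated in the same pot so that the protodesilylation-prone silylphenol is never isolated.

**Ring B hydroxy ester**

Step 4
Reactants: 9 4-hydroxy-2-methoxybenzaldehyde
Product: 10 4-hydroxy-5-iodo-2-methoxybenzaldehyde
Conditions: NIS, TFA (cat.), MeCN, 0 °C to rt
Reagents that add atoms: N-iodosuccinimide, O=C1CCC(=O)N1I
Why: Electrophilic aromatic iodination should go to C5, which is ortho to the hydroxyl, para to the methoxy group and unhindered, whereas C3 is squeezed between two oxygen substituents.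

Step 5
Reactants: 10 4-hydroxy-5-iodo-2-methoxybenzaldehyde; 11 tributyl(3-methylbut-2-en-1-yl)stannane
Product: 12 4-hydroxy-2-methoxy-5-(3-methylbut-2-en-1-yl)benzaldehyde
Conditions: Pd(PPh3)4 (5 mol %), DMF, 90 °C; aq. KF work-up
Reagents that add atoms: none
Why: Stille coupling under neutral conditions tolerates the free phenol and the aldehyde and should give the linear prenyl arene by reductive elimination at the less hindered allyl terminus; it is run before O-allylation so that no arylpalladium species sits next to an allyl ether, which would invite Heck cyclisation.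

Step 6
Reactants: 12 4-hydroxy-2-methoxy-5-(3-methylbut-2-en-1-yl)benzaldehyde
Product: 13 4-(allyloxy)-2-methoxy-5-(3-methylbut-2-en-1-yl)benzaldehyde
Conditions: allyl bromide, K2CO3, acetone, 50 °C
Reagents that add atoms: allyl bromide, C=CCBr
Why: Williamson etherification of the acidic para-formyl phenoxide gives an allyl ether that is inert to fluoride, MgI2 and transfer hydrogenation and can be removed at the end under neutral conditions.

Step 7
Reactants: 13 4-(allyloxy)-2-methoxy-5-(3-methylbut-2-en-1-yl)benzaldehyde
Product: 14 methyl (Z)-2-[4-(allyloxy)-2-methoxy-5-(3-methylbut-2-en-1-yl)phenyl]-3-hydroxyprop-2-enoate (enol form of the α-formyl ester)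
Conditions: N2CHCO2Me (slow addition), HBF4·OEt2 (10 mol %), CH2Cl2, −78 °C
Reagents that add atoms: methyl diazoacetate, COC(=O)C=[N+]=[N-]
Why: Acid-catalysed aldehyde–diazoacetate homologation (aryl-migration branch of the Roskamp-type reaction): the diazo ester adds to the protonated aldehyde and the electron-rich 2,4-dialkoxyaryl group shifts with loss of N2 onto the ester α-carbon, while catalytic acid at −78 °C should spare the prenyl and allyl groups.

Step 8
Reactants: 14 methyl (Z)-2-[4-(allyloxy)-2-methoxy-5-(3-methylbut-2-en-1-yl)phenyl]-3-hydroxyprop-2-enoate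
Product: 15 racemic methyl 2-[4-(allyloxy)-2-methoxy-5-(3-methylbut-2-en-1-yl)phenyl]-3-hydroxypropanoate
Conditions: NaBH4, MeOH, −10 to 0 °C
Reagents that add atoms: none
Why: Chemoselective borohydride reduction of the formyl tautomer should give the primary alcohol without touching the ester or the alkenes; the future C3 centre forms as a racemate, which is intended because it is epimerised later.

**Key step and endgame**

Step 9
Reactants: 8 3,5-dimethoxy-2-(trimethylsilyl)phenyl trifluoromethanesulfonate; 15 racemic methyl 2-[4-(allyloxy)-2-methoxy-5-(3-methylbut-2-en-1-yl)phenyl]-3-hydroxypropanoate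
Product: 17 racemic 3-[4-(allyloxy)-2-methoxy-5-(3-methylbut-2-en-1-yl)phenyl]-5,7-dimethoxychroman-4-one, via 3,5-dimethoxybenzyne 16 (not isolated)
Conditions: CsF (4 equiv), MeCN, rt; 8 (1.5 equiv) added slowly
Reagents that add atoms: none
Why: Proposed new method: fluoride attacks silicon of 8 and triflate leaves to give aryne 16, the primary alkoxide of 15 (formed with fluoride as base) adds to the aryne carbon remote from the flanking methoxy group (future C8a), and the resulting C4a aryl anion attacks the methyl ester and expels methoxide, so that O1–C8a and C4–C4a form in one operation. The closest known reaction type is the fluoride-triggered annulation of arynes with salicylate esters to xanthones (oxygen addition, then intramolecular acyl capture), which has not been shown for an aliphatic β-hydroxy ester with an acidic α-hydrogen. Ring C closes by 6-exo-trig acyl substitution. No stereocentre is set: C3 enters racemic and stays epimerisable beside the new ketone, as the later dynamic reduction requires. The step needs regioselective addition, secured by the methoxy group that becomes the C5 oxygen, whose inductive effect makes the distal aryne carbon the electrophile and stabilises the anion beside it. It also needs acyl capture to outrun proton transfer from the α-C–H and E1cB loss of the hydroxyl, for which the unhindered methyl ester, the six-membered transition state, room temperature and slow release of the aryne are chosen.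

Step 10
Reactants: 17 racemic 3-[4-(allyloxy)-2-methoxy-5-(3-methylbut-2-en-1-yl)phenyl]-5,7-dimethoxychroman-4-one
Product: 18 racemic 3-[4-(allyloxy)-2-methoxy-5-(3-methylbut-2-en-1-yl)phenyl]-5-hydroxy-7-methoxychroman-4-one
Conditions: MgI2·OEt2 (3 equiv), toluene–Et2O, 70 °C; aq. NH4Cl/Na2S2O3
Reagents that add atoms: none
Why: Chelation-controlled ether cleavage: magnesium binds the C4 carbonyl and the peri C5 methoxy oxygen in a six-membered chelate, so iodide should demethylate only that ether and leave the C7 and ring B methyl ethers, the allyl ether and the prenyl group alone.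

Step 11
Reactants: 18 racemic 3-[4-(allyloxy)-2-methoxy-5-(3-methylbut-2-en-1-yl)phenyl]-5-hydroxy-7-methoxychroman-4-one
Product: 19 racemic 5-(allyloxy)-3-[4-(allyloxy)-2-methoxy-5-(3-methylbut-2-en-1-yl)phenyl]-7-methoxychroman-4-one
Conditions: allyl alcohol, PPh3, DIAD, THF, 0 °C to rt
Reagents that add atoms: allyl alcohol, C=CCO
Why: Mitsunobu etherification alkylates the hydrogen-bonded C5 phenol under neutral conditions, which avoids the C3 enolate and base-induced opening of ring C and removes the chelation that would deactivate the C4 ketone toward hydride transfer.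

Step 12
Reactants: 19 racemic 5-(allyloxy)-3-[4-(allyloxy)-2-methoxy-5-(3-methylbut-2-en-1-yl)phenyl]-7-methoxychroman-4-one
Product: 20 (3R,4R)-5-(allyloxy)-3-[4-(allyloxy)-2-methoxy-5-(3-methylbut-2-en-1-yl)phenyl]-7-methoxychroman-4-ol (cis)
Conditions: RuCl(p-cymene)[(R,R)-TsDPEN] (3 mol %), HCO2H/Et3N (amine-rich), EtOAc, 40 °C
Reagents that add atoms: none
Why: Noyori-type asymmetric transfer hydrogenation with dynamic kinetic resolution: C3 epimerises through the enol under the amine, the (R,R) catalyst delivers hydride to the ketone face that gives the 4R carbinol, and it reduces fastest the enantiomer whose C3 aryl group lies anti to the incoming hydride, so the cis (3R,4R) alcohol should result.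

Step 13
Reactants: 20 (3R,4R)-5-(allyloxy)-3-[4-(allyloxy)-2-methoxy-5-(3-methylbut-2-en-1-yl)phenyl]-7-methoxychroman-4-ol
Product: 21 (3R,4R)-3-[4-hydroxy-2-methoxy-5-(3-methylbut-2-en-1-yl)phenyl]-7-methoxychromane-4,5-diol (cis; CNP0265409.1)
Conditions: Pd(PPh3)4 (5 mol %), morpholine (10 equiv), THF, rt
Reagents that add atoms: none
Why: Tsuji–Trost deallylation: zerovalent palladium ionises both aryl allyl ethers and morpholine traps the allyl fragments, freeing the two phenols under neutral conditions that should leave the acid-sensitive ortho-hydroxybenzylic alcohol, the prenyl group and both stereocentres untouched.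

**Compound list**

1 | 3,5-dimethoxyphenol | COc1cc(O)cc(OC)c1 | starting material
2 | 3,5-dimethoxyphenyl N-isopropylcarbamate | COc1cc(OC)cc(OC(=O)NC(C)C)c1 | intermediate
3 | 3,5-dimethoxyphenyl N-(tert-butyldimethylsilyl)-N-isopropylcarbamate | COc1cc(OC)cc(OC(=O)N(C(C)C)[Si](C)(C)C(C)(C)C)c1 | intermediate (not isolated)
4 | 2-lithio-3,5-dimethoxyphenyl N-(tert-butyldimethylsilyl)-N-isopropylcarbamate | [Li]c1c(OC)cc(OC)cc1OC(=O)N(C(C)C)[Si](C)(C)C(C)(C)C | intermediate (not isolated)
5 | 3,5-dimethoxy-2-(trimethylsilyl)phenyl N-(tert-butyldimethylsilyl)-N-isopropylcarbamate | C[Si](C)(C)c1c(OC)cc(OC)cc1OC(=O)N(C(C)C)[Si](C)(C)C(C)(C)C | intermediate (not isolated)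
6 | 3,5-dimethoxy-2-(trimethylsilyl)phenyl N-isopropylcarbamate | C[Si](C)(C)c1c(OC)cc(OC)cc1OC(=O)NC(C)C | intermediate
7 | 3,5-dimethoxy-2-(trimethylsilyl)phenol | C[Si](C)(C)c1c(O)cc(OC)cc1OC | intermediate (not isolated)
8 | 3,5-dimethoxy-2-(trimethylsilyl)phenyl trifluoromethanesulfonate | COc1cc(OC)c([Si](C)(C)C)c(OS(=O)(=O)C(F)(F)F)c1 | intermediate
9 | 4-hydroxy-2-methoxybenzaldehyde | COc1cc(O)ccc1C=O | starting material
10 | 4-hydroxy-5-iodo-2-methoxybenzaldehyde | COc1cc(O)c(I)cc1C=O | intermediate
11 | tributyl(3-methylbut-2-en-1-yl)stannane | CC(C)=CC[Sn](CCCC)(CCCC)CCCC | starting material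
12 | 4-hydroxy-2-methoxy-5-(3-methylbut-2-en-1-yl)benzaldehyde | COc1cc(O)c(CC=C(C)C)cc1C=O | intermediate
13 | 4-(allyloxy)-2-methoxy-5-(3-methylbut-2-en-1-yl)benzaldehyde | COc1cc(OCC=C)c(CC=C(C)C)cc1C=O | intermediate
14 | methyl (Z)-2-[4-(allyloxy)-2-methoxy-5-(3-methylbut-2-en-1-yl)phenyl]-3-hydroxyprop-2-enoate | COC(=O)/C(=C\O)c1cc(CC=C(C)C)c(OCC=C)cc1OC | intermediate
15 | racemic methyl 2-[4-(allyloxy)-2-methoxy-5-(3-methylbut-2-en-1-yl)phenyl]-3-hydroxypropanoate | COC(=O)C(CO)c1cc(CC=C(C)C)c(OCC=C)cc1OC | intermediate
16 | 3,5-dimethoxybenzyne | COC1=CC#CC(OC)=C1 | intermediate (not isolated)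
17 | racemic 3-[4-(allyloxy)-2-methoxy-5-(3-methylbut-2-en-1-yl)phenyl]-5,7-dimethoxychroman-4-one | COc1cc(OC)c2c(c1)OCC(c1cc(CC=C(C)C)c(OCC=C)cc1OC)C2=O | intermediate
18 | racemic 3-[4-(allyloxy)-2-methoxy-5-(3-methylbut-2-en-1-yl)phenyl]-5-hydroxy-7-methoxychroman-4-one | COc1cc(O)c2c(c1)OCC(c1cc(CC=C(C)C)c(OCC=C)cc1OC)C2=O | intermediate
19 | racemic 5-(allyloxy)-3-[4-(allyloxy)-2-methoxy-5-(3-methylbut-2-en-1-yl)phenyl]-7-methoxychroman-4-one | COc1cc(OCC=C)c2c(c1)OCC(c1cc(CC=C(C)C)c(OCC=C)cc1OC)C2=O | intermediate
20 | (3R,4R)-5-(allyloxy)-3-[4-(allyloxy)-2-methoxy-5-(3-methylbut-2-en-1-yl)phenyl]-7-methoxychroman-4-ol | COc1cc(OCC=C)c2c(c1)OC[C@@H](c1cc(CC=C(C)C)c(OCC=C)cc1OC)[C@H]2O | intermediate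
21 | (3R,4R)-3-[4-hydroxy-2-methoxy-5-(3-methylbut-2-en-1-yl)phenyl]-7-methoxychromane-4,5-diol | COc1cc(O)c2c(c1)OC[C@@H](c1cc(CC=C(C)C)c(O)cc1OC)[C@H]2O | target

**Step count and risks**

Total: 13 steps (3 to the ring A silyl triflate, 5 to the ring B hydroxy ester, the key step, 4 after it). Longest linear sequence: 10 steps (steps 4 to 13, from 4-hydroxy-2-methoxybenzaldehyde).

The three steps most likely to fail:

1. Step 9 (key step). The hydroxy ester may lose water under fluoride before it adds to the aryne, the aryl anion may be protonated by the α-C–H before it reaches the ester, or the enolisable product may react with further aryne. The fallback uses known chemistry, sets out from 15 and returns at 17. Compound 15 would be treated with MsCl and Et3N in CH2Cl2 (0 °C to rt), which should pass through the methyl 3-(mesyloxy)-2-arylpropanoate F1 in the flask and eliminate to the methyl 2-arylacrylate F2. LiOH in THF/H2O would then give the 2-arylacrylic acid F3. Heating F3 with 8 and CsF in THF (sealed vessel, about 125 °C) should regenerate aryne 16; the carboxylate oxygen adds to it, the aryl anion takes over the acyl group to give the ortho-hydroxyaryl vinyl ketone F4 in the flask, and its phenoxide closes ring C by 6-endo-trig oxa-Michael addition to 17. This known carboxylic acid–aryne insertion/oxa-Michael route to chroman-4-ones makes the elimination part of the plan and has no α-hydrogen to lose; the same methoxy group controls the regiochemistry.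

2. Step 7. The acid may add to or cyclise the prenyl group, or hydride instead of aryl may migrate and give the β-keto ester. The fallback is acid-free, sets out from 13 and returns at 15. CHCl3 and DBU should add to the aldehyde to give the trichloromethyl carbinol F5. NaBH4 and NaOH in t-BuOH (55 °C) should convert it by reductive Jocic-type homologation, through the gem-dichloroepoxide, into the arylacetic acid F6. MeI and K2CO3 in DMF would give the methyl arylacetate F7, and base-catalysed aldol addition to formaldehyde (paraformaldehyde, NaOMe cat., DMSO, rt) would hydroxymethylate it to 15.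

3. Step 12. Hydride transfer to the electron-rich, peri-alkoxy ketone may be slow and C3 epimerisation may not keep pace, so that cis selectivity and enantiomeric purity erode. The fallback separates the two controls, sets out from 19 and returns at 20. LiBH(s-Bu)3 in THF at −78 °C should attack anti to the C3 aryl group and give the racemic cis alcohol F8. Preparative chromatography on a chiral stationary phase would then resolve it, and the (3R,4R) enantiomer is 20.

**Further compounds**

F1 | step 9 | racemic methyl 2-[4-(allyloxy)-2-methoxy-5-(3-methylbut-2-en-1-yl)phenyl]-3-(methylsulfonyloxy)propanoate | COC(=O)C(COS(C)(=O)=O)c1cc(CC=C(C)C)c(OCC=C)cc1OC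
F2 | step 9 | methyl 2-[4-(allyloxy)-2-methoxy-5-(3-methylbut-2-en-1-yl)phenyl]prop-2-enoate | COC(=O)C(=C)c1cc(CC=C(C)C)c(OCC=C)cc1OC
F3 | step 9 | 2-[4-(allyloxy)-2-methoxy-5-(3-methylbut-2-en-1-yl)phenyl]prop-2-enoic acid | OC(=O)C(=C)c1cc(CC=C(C)C)c(OCC=C)cc1OC
F4 | step 9 | 2-[4-(allyloxy)-2-methoxy-5-(3-methylbut-2-en-1-yl)phenyl]-1-(2-hydroxy-4,6-dimethoxyphenyl)prop-2-en-1-one | COc1cc(O)c(C(=O)C(=C)c2cc(CC=C(C)C)c(OCC=C)cc2OC)c(OC)c1
F5 | step 7 | racemic 1-[4-(allyloxy)-2-methoxy-5-(3-methylbut-2-en-1-yl)phenyl]-2,2,2-trichloroethanol | COc1cc(OCC=C)c(CC=C(C)C)cc1C(O)C(Cl)(Cl)Cl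
F6 | step 7 | 2-[4-(allyloxy)-2-methoxy-5-(3-methylbut-2-en-1-yl)phenyl]acetic acid | COc1cc(OCC=C)c(CC=C(C)C)cc1CC(=O)O
F7 | step 7 | methyl 2-[4-(allyloxy)-2-methoxy-5-(3-methylbut-2-en-1-yl)phenyl]acetate | COc1cc(OCC=C)c(CC=C(C)C)cc1CC(=O)OC
F8 | step 12 | racemic cis-5-(allyloxy)-3-[4-(allyloxy)-2-methoxy-5-(3-methylbut-2-en-1-yl)phenyl]-7-methoxychroman-4-ol, (3R,4R) and (3S,4S) | COc1cc(OCC=C)c2c(c1)OC[C@@H](c1cc(CC=C(C)C)c(OCC=C)cc1OC)[C@H]2O.COc1cc(OCC=C)c2c(c1)OC[C@H](c1cc(CC=C(C)C)c(OCC=C)cc1OC)[C@@H]2O
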